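**Plan**

1. Retrosynthesis: the dihydropyran is cut at O–C4 and C1′–C5 (retro oxa-[4+2]) to (−)-β-caryophyllene and an acyl-substituted alkylidene trione. Its cis-2-ene-1,4-dione (O=C2′–C1′H=C–C=O) is read as a furan one oxidation level lower, and the furan is cut (Paal–Knorr, enolate alkylation) to syncarpic acid and 1-bromo-3-methylbutan-2-one. Locants: C4/C5 are caryophyllane carbons, C1′ is the pyran CH bearing the isobutyryl group, C2′ is its C=O.
2. Forward: the trione ring is made first (fourfold C-methylation of phloroacetophenone, deacetylation), then C-alkylation, then the furan ring. The dihydropyran ring is closed last, onto the intact nine- and four-membered rings, by oxidative furan opening and cycloaddition; no glyoxal and no condensation catalyst meet the terpene.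
3. Enabling feature: the furan C3 (future C1′) and the alkene carbon C5 are both nucleophilic and are joined only after a two-electron oxidation of the furan. This works because the tetramethyl trione ring is locally symmetric (both ring C=O equivalent, so alkene geometry is irrelevant and the acyl group can sit outside) and because the (E)-C4=C5 bond in the nine-membered ring is strained.
4. Stereochemistry: C1 and C9 come from the terpene; C4 and C5 from suprafacial addition to the E-alkene on its exposed face; C1′ from the endo/exo choice of the cycloaddition.

Key step: step 5

**Route**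

Step 1
Reactants: 1 1-(2,4,6-trihydroxyphenyl)ethan-1-one
Product: 2 2-acetyl-3-hydroxy-4,4,6,6-tetramethylcyclohex-2-ene-1,5-dione (acetylsyncarpic acid)
Conditions: NaOMe (5 equiv), MeI (6 equiv), MeOH, 0 °C to reflux; dilute HCl work-up
Reagents that add atoms: iodomethane, CI
Why: Exhaustive C-methylation of a phloroglucinol (dearomatising enolate alkylation): the acetyl group blocks one ring carbon, and each of the two free ring carbons is methylated twice in a protic medium that favours C- over O-alkylation; no stereocentre is formed.

Step 2
Reactants: 2 acetylsyncarpic acid
Product: 3 3-hydroxy-4,4,6,6-tetramethylcyclohex-2-ene-1,5-dione (syncarpic acid)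
Conditions: 6 M aq. HCl, reflux
Reagents that add atoms: none
Why: Acid-mediated retro-Claisen deacylation: water adds to the exocyclic acetyl carbonyl of the β-triketone and acetic acid is expelled, while the gem-dimethyl carbons prevent rearomatisation; no stereocentre is formed.

Step 3
Reactants: 3 syncarpic acid; 4 1-bromo-3-methylbutan-2-one
Product: 5 3-hydroxy-4,4,6,6-tetramethyl-2-(3-methyl-2-oxobutyl)cyclohex-2-ene-1,5-dione
Conditions: KOH (1.0 equiv), MeOH–H2O, 0 °C to rt; cold dilute HCl to pH 3
Reagents that add atoms: none
Why: SN2 C-alkylation of a cyclic β-diketone enolate with a primary α-bromo ketone: the hydrogen-bonded enolate should react at carbon with the soft, unhindered electrophile, and one equivalent of base limits double alkylation; no stereocentre is formed.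

Step 4
Reactants: 5 C-alkylated trione
Product: 6 5,5,7,7-tetramethyl-2-(propan-2-yl)-1-benzofuran-4,6(5H,7H)-dione
Conditions: TsOH·H2O (10 mol %), PhMe, reflux, Dean–Stark
Reagents that add atoms: none
Why: Paal–Knorr furan synthesis: the enol oxygen adds to the side-chain ketone and the hemiketal loses water to give the aromatic furan, whose 2-isopropyl regiochemistry is fixed by the C-alkylation of step 3; no stereocentre is formed.

Step 5
Reactants: 6 fused 2-isopropylfuran; 7 (−)-β-caryophyllene
Product: 9 Tomentodione R, via enetrione 8 (not isolated)
Conditions: DMDO (1.05 equiv, acetone solution), CH2Cl2, −20 to 0 °C; volatiles largely removed at 0 °C (not to dryness); then 7 (2 equiv), CH2Cl2, 0 °C to rt, dark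
Reagents that add atoms: dimethyldioxirane, CC1(C)OO1
Why: Dimethyldioxirane should epoxidise the electron-rich C2=C3 enol-ether bond of furan 6, and the furan epoxide opens by a six-electron reorganisation to the cis-2-ene-1,4-dione 8 (closest known reaction: dioxirane oxidation of alkylfurans to Z-enediones), in which the exocyclic C1′=C bond and either ring carbonyl form an s-cis-locked 1-oxadiene. 8 then adds to the strained (E)-C4=C5 bond of 7 in an inverse-electron-demand oxa-Diels–Alder reaction, the established mode of union of alkylidene β-triketones and o-quinone methides with β-caryophyllene. The dihydropyran closes by a concerted, asynchronous suprafacial [4+2] (C1′–C5 bond leading, O–C4 bond lagging), so oxygen goes to the tertiary C4 without a free C4 cation that could cyclise across the nine-membered ring. C4 and C5 are set together: the E-geometry is transferred into the trans 4-Me/5-H ring fusion, and the diene adds to the exposed outer face of the alkene in the ground-state conformers fixed by C1 and C9 (the face epoxidised in (−)-caryophyllene oxide), which should give 4R,5S. C1′ is set by the transition state in which the isobutyryl group takes the outside position of the diene terminus (open to either alkene geometry because the two ring carbonyls are equivalent) and the trione ring lies over the H-5/C-3 edge of the alkene, which places the acyl group cis to H-5 (1′S); because C1′–H is α to the ketone, a 1′-epimer fraction remains open to re-equilibration through the enolate. The step needs selectivity for the endocyclic over the exocyclic alkene (secured by trans-cycloalkene strain), for the ring C=O oxadiene over the isobutyryl C=O oxadiene (the former is s-cis locked and creates no quaternary spiro carbon) and for cycloaddition over ene reaction, and it keeps oxidant and acid away from 7 because the dioxirane is consumed or evaporated before 7 is added.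

**Compound list**

1 | 1-(2,4,6-trihydroxyphenyl)ethan-1-one (2′,4′,6′-trihydroxyacetophenone) | CC(=O)c1c(O)cc(O)cc1O | starting material
2 | 2-acetyl-3-hydroxy-4,4,6,6-tetramethylcyclohex-2-ene-1,5-dione (acetylsyncarpic acid) | CC(=O)C1=C(O)C(C)(C)C(=O)C(C)(C)C1=O | intermediate
3 | 3-hydroxy-4,4,6,6-tetramethylcyclohex-2-ene-1,5-dione (syncarpic acid) | CC1(C)C(=O)C=C(O)C(C)(C)C1=O | intermediate
4 | 1-bromo-3-methylbutan-2-one | CC(C)C(=O)CBr | starting material
5 | 3-hydroxy-4,4,6,6-tetramethyl-2-(3-methyl-2-oxobutyl)cyclohex-2-ene-1,5-dione | CC(C)C(=O)CC1=C(O)C(C)(C)C(=O)C(C)(C)C1=O | intermediate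
6 | 5,5,7,7-tetramethyl-2-(propan-2-yl)-1-benzofuran-4,6(5H,7H)-dione | CC(C)c1cc2c(o1)C(C)(C)C(=O)C(C)(C)C2=O | intermediate
7 | (−)-β-caryophyllene, (1R,4E,9S)-4,11,11-trimethyl-8-methylidenebicyclo[7.2.0]undec-4-ene | C/C/1=C\CCC(=C)[C@H]2CC([C@@H]2CC1)(C)C | starting material
8 | 4,4,6,6-tetramethyl-2-(3-methyl-2-oxobutylidene)cyclohexane-1,3,5-trione (enetrione; formed in the flask, not isolated) | CC(C)C(=O)C=C1C(=O)C(C)(C)C(=O)C(C)(C)C1=O | intermediate
9 | Tomentodione R, the (1R,4R,5S,9S,1′S) adduct: dihydropyran fused at C4–C5 of the caryophyllane skeleton (O on C4, C1′ on C5, trans 4-Me/5-H), C1′ bearing the isobutyryl group cis to H-5 and fused through the enol-ether bond to the tetramethylcyclohexanedione ring; exocyclic methylene and gem-dimethylcyclobutane retained | C=C1CC[C@H]2[C@H](C(=O)C(C)C)C3=C(O[C@]2(C)CC[C@@H]2[C@@H]1CC2(C)C)C(C)(C)C(=O)C(C)(C)C3=O | target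

**Count**

Total steps: 5. Longest linear sequence: 5 steps (1 → 2 → 3 → 5 → 6 → 9); 4 and 7 are bought and enter in steps 3 and 5.

**Steps most likely to fail, with fallbacks**

Step 5. The epoxidation of the acyl-deactivated furan may be slow or unselective. The free enetrione may be lost to hydration or self-cycloaddition during the solvent change. The exocyclic methylene may undergo an ene reaction, and the cycloaddition may leak to the 1′-epimer or to the other alkene face. The fallback generates the same oxadiene by condensation instead of oxidation and sets out from 3 and 7. 3-Methyl-2-oxobutanal F1 is prepared by SeO2 oxidation of commercial 3-methylbutan-2-one in dioxane–water. It is condensed with 3 under ethylenediammonium diacetate or L-proline catalysis in CH2Cl2 at rt with 7 present from the start. The aldol adduct 3-hydroxy-2-(1-hydroxy-3-methyl-2-oxobutyl)-4,4,6,6-tetramethylcyclohex-2-ene-1,5-dione F2 should dehydrate slowly (Knoevenagel) to 8, which is captured by 7 as it forms. The fallback returns to the route at 9 and bypasses steps 3 and 4.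

Step 3. The ambident trione enolate may be alkylated on oxygen, which after step 4 would lead to the 3-isopropyl furan regioisomer, or twice on carbon. The fallback builds the furan by carbenoid [3+2] cycloaddition and sets out from 3. PhI(OAc)2 and KOH in MeOH at 0 °C should give the iodonium ylide 4,4,6,6-tetramethyl-2-(phenyl-λ3-iodanylidene)cyclohexane-1,3,5-trione F3. With 3-methylbut-1-yne and catalytic Rh2(OAc)4 or Cu(acac)2 in CH2Cl2, F3 should give the furan with the carbenoid carbon bonded to the terminal alkyne carbon, so that the isopropyl group ends next to oxygen. The fallback returns to the route at 6 and bypasses 5 and step 4.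

Step 4. Acid and heat may cleave the β-triketone (retro-Claisen) or stop at the hemiketal instead of completing the cyclodehydration. The fallback bypasses the furan and sets out from 5. NBS in CH2Cl2 at 0 °C should brominate the enolised ring carbon to give 2-bromo-4,4,6,6-tetramethyl-2-(3-methyl-2-oxobutyl)cyclohexane-1,3,5-trione F4. After filtration, 2,6-lutidine and 7 are added; β-elimination of HBr through the C1′ enolate of the isobutyryl ketone should release 8 in the presence of the terpene. The fallback returns to the route at 8 and so at 9.

**Further compounds**

F1 | step 5 | 3-methyl-2-oxobutanal | CC(C)C(=O)C=O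
F2 | step 5 | 3-hydroxy-2-(1-hydroxy-3-methyl-2-oxobutyl)-4,4,6,6-tetramethylcyclohex-2-ene-1,5-dione (racemic, not isolated) | CC(C)C(=O)C(O)C1=C(O)C(C)(C)C(=O)C(C)(C)C1=O
F3 | step 3 | 4,4,6,6-tetramethyl-2-(phenyl-λ3-iodanylidene)cyclohexane-1,3,5-trione (iodonium ylide, zwitterion) | CC1(C)C(=O)C(C)(C)C([O-])=C([I+]c2ccccc2)C1=O
F4 | step 4 | 2-bromo-4,4,6,6-tetramethyl-2-(3-methyl-2-oxobutyl)cyclohexane-1,3,5-trione | CC(C)C(=O)CC1(Br)C(=O)C(C)(C)C(=O)C(C)(C)C1=O
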